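## Structural features

3,5,6-Tribromo-1H-indole is a flat, achiral bicycle: a benzene ring fused to a pyrrole ring through the C3a–C7a bond, with a free N1–H. It has no stereocentre, so no stereocentres stand next to each other and the problem is purely one of regiochemistry. There are three C–Br bonds: one on the pyrrole β-carbon C3 and two on the neighbouring benzo carbons C5 and C6, while C2, C4 and C7 keep their hydrogens. The C3 bromine is easy to place, because C3 is the most nucleophilic carbon of an N–H indole, but an N-unprotected 3-bromoindole is sensitive to acid, light and oxidants, so this bond is best made last. The real difficulty is the vicinal 5,6-dibromo pattern: electrophilic bromination of an indole does not deliver it cleanly, so both benzo bromines must be in place when the benzo ring is formed. All C–Br bonds, vinylic at first and aromatic later, must survive the remaining steps, which excludes reducing metals, hydrogenation catalysts and organolithium reagents. The key step uses the fact that the chain C4–C5–C6–C7, with bromine on its two inner carbons, is the carbon skeleton of 2,3-dibromobuta-1,3-diene, and that the fusion bond C3a–C7a is the C2–C3 bond of a pyrrole. A [4+2] cycloaddition across that pyrrole bond therefore builds the six-membered ring with both bromines already on it.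

## Logic of the disconnections

12 ⇒ 11. The C3–Br bond is cut first. C3 of 11 is its enamine-type and most nucleophilic carbon, so this is the one C–Br bond that needs no directing device, and making it last keeps the fragile 3-bromoindole unit out of every other step. The gain is the removal of the only sensitive function. The forward step must stop after one bromination and spare C2 and the nitrogen.

11 ⇒ 10. The N1–H bond is exchanged for an N1–S bond, which puts the arenesulfonyl group back on nitrogen. The group is needed further back as an activating group, and it also shields the pyrrole ring from the oxidant of the dehydrogenation. Nothing is gained in skeleton. The forward step must cleave N–S with a nucleophilic base that leaves two aryl bromides alone.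

10 ⇒ 9. No skeletal bond is cut; two hydrogens are put back on C4 and C7. The benzo ring becomes a 1,4-cyclohexadiene whose isolated C5=C6 double bond carries both bromines, which is the retron of a butadiene cycloaddition. The forward step must remove exactly the two doubly activated methylene hydrogens and must not eliminate a bromine together with a hydrogen. Both bromines sit on sp2 carbons, so no such elimination is set up.

9 ⇒ 4 + 7 (through 8). A nitro group on C3a and a hydrogen on C7a are formally added back, and then C3a–C4 and C7–C7a are cut. This is the largest simplification: one ring and two C–C bonds are undone at once, and the bicycle falls into a monocyclic pyrrole and an acyclic, symmetrical four-carbon diene that carries both benzo bromines. The forward step must occur at the nitro-bearing C2–C3 bond of 4 and not at C4–C5. In addition, 7 must reach its s-cis form and survive the temperature that an aromatic dienophile requires, and 8 must then lose the nitro group and the C7a hydrogen to restore the pyrrole.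

4 ⇒ 1 + 2 (through 3). The N–S bond is cut. Both pieces are purchasable and the nitro group is already on C3, so no pyrrole nitration with its regiochemical problem enters the route. The forward step is the N-sulfonylation of an acidic but weakly nucleophilic pyrrole, which calls for full deprotonation first.

7 ⇒ 5 (through 6). No atom is removed: the two bromines move from the inner carbons to the terminal carbons and the two double bonds merge into one triple bond. 5 is the storable isomer, whereas 7 polymerises and should be made only when needed. The forward step is therefore an isomerisation by two successive allylic (SN2′) bromide transpositions, not a hydrobromination, and it must be driven past the allene stage 6.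

## Other disconnections considered

Alternative 1: The cut runs through C4–C5 and C6–C7, so that C5 and C6 come from an alkyne and C4, C3a, C7a and C7 from the diene half of a pyrrole-fused 2-pyranone.
- Forward key step: the pyranone 1-{[2-(trimethylsilyl)ethoxy]methyl}pyrano[3,4-b]pyrrol-5(1H)-one A2 would add the alkyne 1,2-bis(pinacolboryl)ethyne A3 in a [4+2] cycloaddition. The bridged lactone adduct would aromatise by decarboxylative cycloreversion to 5,6-bis(pinacolboryl)-1-{[2-(trimethylsilyl)ethoxy]methyl}-1H-indole A1. A twofold bromodeboronation under oxidising copper conditions would then give 5,6-dibromo-1-{[2-(trimethylsilyl)ethoxy]methyl}-1H-indole A4, followed by removal of the N-substituent and C3 bromination.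
- In its favour: the cycloreversion delivers the aromatic benzo ring directly, so no separate dehydrogenation is needed, and both partners are thermally robust whereas 7 polymerises. On these two points the alternative is the better plan. The symmetric alkyne removes any regiochemical question exactly as the symmetric diene does in the chosen plan, so there the two are equal.
- Against it: A2 is not purchasable and would have to be assembled over several steps from a 2,3-difunctionalised pyrrole. Pyranones of this kind without a substituent next to the ring oxygen are sensitive. An alkynyl boronate is itself a sluggish dienophile, so this key step would also need prolonged heating. The bromines are not carried through the key step but must be introduced afterwards at two adjacent, hindered positions.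
- Comparison: in structure, both plans build the benzo ring onto an existing pyrrole and differ only in which pair of bonds is formed. In mechanism, both are pericyclic additions followed by loss of a small molecule. In step economy, the alternative is expected to be longer by the synthesis of A2 and by the C–B to C–Br exchange, which outweighs the dehydrogenation it saves.

Alternative 2: The cut is the C2=C3 bond of the pyrrole ring, which leads back to an ortho-formyl formanilide.
- Forward key step: a low-valent titanium reagent would couple the aldehyde carbon and the formamide carbon of N-(4,5-dibromo-2-formylphenyl)formamide A5 reductively, with loss of both oxygens, to give 5,6-dibromo-1H-indole A6, the same compound as 11.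
- In its favour: the bromine pattern is fixed by the benzene precursor from the outset and no nitrogen protecting group is needed. A6 is one step from the target, where the chosen plan needs three steps after its key step, so on the length of the endgame the alternative is clearly better.
- Against it: this kind of carbonyl–amide coupling is at its best with ketones and substituted amides. An aldehyde paired with a formamide is its least favourable case, because the aldehyde is the carbonyl most prone to intermolecular pinacol-type coupling and to plain reduction. The aryl C–Br bonds may not be inert to the reductant at reflux. A5 also requires 2-amino-4,5-dibromobenzaldehyde A7, whose substitution pattern is not the one that direct electrophilic bromination of an aminobenzaldehyde produces and which is prone to self-condensation.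
- Comparison: in structure, the alternative adds the pyrrole ring to a finished dibromobenzene, the reverse of the chosen plan. In mechanism, it forms one bond by electron transfer where the chosen plan forms two by a pericyclic process, so its risk is chemoselectivity while that of the chosen plan is reactivity. In step economy, the two are expected to be about equal once the preparation of A7 is counted.

Alternative 3: The cuts are N1–C7a and C3–C3a, the two bonds that tie the five-membered ring to the arene, which leads back to an aryne and a dehydroamino ester.
- Forward key step: fluoride would release 4,5-dibromobenzyne A8 from 4,5-dibromo-2-(trimethylsilyl)phenyl trifluoromethanesulfonate A9. The carbamate nitrogen of methyl 2-[(tert-butoxycarbonyl)amino]acrylate A10 would add to the aryne, and the aryl anion so formed would close onto the terminal acrylate carbon in a 5-endo-trig sense. The product would be racemic methyl 1-(tert-butoxycarbonyl)-5,6-dibromoindoline-2-carboxylate A11.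
- In its favour: the annulation would run at ambient temperature and belongs to a reaction type established for carbamate-protected dehydroalanine esters, so its key step is the more secure one. The aryne is symmetric, so regiochemistry is no more of an issue than with 7.
- Against it: A11 is at the indoline oxidation level and carries one carbon too many. Ester hydrolysis, decarboxylation, removal of the carbamate and dehydrogenation would be needed before C3 can be brominated, and its C2 stereocentre would be made only to be destroyed. A9 is itself a multistep compound.
- Comparison: in structure, the alternative, like alternative 2, brings in the complete dibromobenzene ring and builds the five-membered ring, whereas the chosen plan builds the six-membered ring. In mechanism, it is a polar, stepwise addition–cyclisation against a concerted cycloaddition. In step economy, it is expected to be clearly longer than the chosen plan both before and after the key step.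

Key step: step 3

Assumption: 1 and 5 are bought as catalogue chemicals, and 7 is never stored neat but handled as a cold, BHT-inhibited solution.

Correction: 5 and 7 are isomers (C4H4Br2), so step 2 is a bromide-shuttled double allylic transposition and not an addition of HBr, which would lead to a tribromobutene.

## Route

Step 1
Reactants: 1 3-nitro-1H-pyrrole; 2 4-toluenesulfonyl chloride
Product: 4 3-nitro-1-tosyl-1H-pyrrole, via sodium 3-nitropyrrol-1-ide 3 (not isolated)
Conditions: NaH (1.1 equiv), THF, 0 °C; then 2, 0 °C → rt
Reagents that add atoms: 4-toluenesulfonyl chloride (compound 2), Cc1ccc(cc1)S(Cl)(=O)=O
Why: NaH removes the acidic N–H of 1 to give the nitro-stabilised anion 3, whose nitrogen attacks the sulfonyl chloride 2 with loss of chloride (N-sulfonylation of a pyrrolide). The sulfonyl group serves as protecting group and as the second acceptor that the cycloaddition needs.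

Step 2
Reactants: 5 1,4-dibromobut-2-yne
Product: 7 2,3-dibromobuta-1,3-diene, via 3,4-dibromobuta-1,2-diene 6 (not isolated)
Conditions: CuBr (0.2 equiv), NH4Br, 48% aq HBr, 50 °C; extraction into toluene containing BHT, kept at −20 °C
Reagents that add atoms: none
Why: Bromide, assisted by CuBr, attacks C2 of 5 in an SN2′ sense and expels the remote propargylic bromide to give the bromoallene 6; a second SN2′ attack at the central allene carbon expels the remaining allylic bromide and leaves the conjugated diene 7 (propargyl–allenyl–dienyl halide rearrangement, the reaction type of the chloroprene process). The net change is an isomerisation, so bromide only shuttles, and 7 is kept cold, dilute and inhibited because 2,3-dihalobutadienes polymerise.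

Step 3
Reactants: 4 3-nitro-1-tosyl-1H-pyrrole; 7 2,3-dibromobuta-1,3-diene
Product: 9 5,6-dibromo-1-tosyl-4,7-dihydro-1H-indole, via cis-fused 3a-nitro cycloadduct 8 (not isolated)
Conditions: 7 (5 equiv, added in portions), BHT (cat.), toluene, sealed tube, 150 °C
Reagents that add atoms: none
Why: The s-cis form of 7 adds suprafacially, in a thermal normal-demand [4+2] cycloaddition, across the C2–C3 π-bond of 4, whose LUMO is lowered by the C3 nitro group and the N-sulfonyl group, so that C3a–C4 and C7–C7a form in one concerted step and the cis-fused adduct 8 results. In 8 the nitro group on C3a and the hydrogen on C7a, which is activated by the adjacent sulfonamide nitrogen, are lost thermally as nitrous acid, and the regained pyrrole aromaticity drives this step and makes the overall process irreversible. The closest known reaction type is the use of N-sulfonyl 3-nitropyrroles and 3-nitroindoles as dienophiles toward alkyl- and oxygen-substituted butadienes with denitration in the same pot; 7 is a weaker donor than those dienes, hence the excess of diene, the inhibitor and the forcing temperature. The one ring that is closed, the six-membered carbocycle, is closed by intermolecular cycloaddition and not by a stepwise cyclisation. The two ring-fusion stereocentres of 8 are set cis by the suprafacial addition but both are erased on elimination, so 9 contains no stereocentre. The selectivity needed is for the nitro-bearing C2–C3 bond over the C4–C5 bond of 4, and the nitro group secures it twice, as the activating group and as the leaving group that only this adduct can lose; orientation is no issue because 7 is symmetric. The vinylic C–Br bonds take no part, since neither is allylic to a leaving group or set up for elimination.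

Step 4
Reactants: 9 5,6-dibromo-1-tosyl-4,7-dihydro-1H-indole
Product: 10 5,6-dibromo-1-tosyl-1H-indole
Conditions: DDQ (1.1 equiv), toluene, rt → 60 °C
Reagents that add atoms: none
Why: DDQ abstracts hydride from a C4/C7 methylene that is both allylic and benzylic to the pyrrole, and proton loss then aromatises the 1,4-cyclohexadiene ring (quinone dehydrogenation of a dihydroarene). Both bromines sit on sp2 carbons, so only the two ring hydrogens can leave, and any 10 already formed in step 3 is simply carried through.

Step 5
Reactants: 10 5,6-dibromo-1-tosyl-1H-indole
Product: 11 5,6-dibromo-1H-indole
Conditions: KOH (3 equiv), MeOH/THF/H2O, 60 °C; aq NH4Cl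
Reagents that add atoms: none
Why: Hydroxide or methoxide attacks sulfur and expels the indolide, a good leaving group made better by the two bromines (basic N-desulfonylation of an indole). Aryl bromides are inert to these conditions.

Step 6
Reactants: 11 5,6-dibromo-1H-indole
Product: 12 3,5,6-tribromo-1H-indole
Conditions: NBS (1.0 equiv), DMF, 0 °C, dark
Reagents that add atoms: N-bromosuccinimide, O=C1CCC(=O)N1Br
Why: C3 of the free indole is by far its most nucleophilic position and the dibrominated benzo ring is deactivated, so one equivalent of NBS should brominate C3 only (electrophilic aromatic substitution). The product is worked up cold, without acid and shielded from light because 3-bromoindoles are labile.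

## Compound list

1 | 3-nitro-1H-pyrrole | [O-][N+](=O)c1cc[nH]c1 | starting material
2 | 4-toluenesulfonyl chloride (tosyl chloride) | Cc1ccc(cc1)S(Cl)(=O)=O | starting material
3 | sodium 3-nitropyrrol-1-ide | [Na+].[O-][N+](=O)c1cc[n-]c1 | intermediate
4 | 3-nitro-1-tosyl-1H-pyrrole (1-(4-methylbenzenesulfonyl)-3-nitro-1H-pyrrole) | Cc1ccc(cc1)S(=O)(=O)n1ccc(c1)[N+]([O-])=O | intermediate
5 | 1,4-dibromobut-2-yne | BrCC#CCBr | starting material
6 | 3,4-dibromobuta-1,2-diene | C=C=C(Br)CBr | intermediate
7 | 2,3-dibromobuta-1,3-diene | C=C(Br)C(Br)=C | intermediate
8 | cis-5,6-dibromo-3a-nitro-1-tosyl-3a,4,7,7a-tetrahydro-1H-indole (racemic; 3a-nitro and 7a-hydrogen on the same face; one enantiomer drawn) | [O-][N+](=O)[C@]12CC(Br)=C(Br)C[C@H]1N(S(=O)(=O)c3ccc(C)cc3)C=C2 | intermediate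
9 | 5,6-dibromo-1-tosyl-4,7-dihydro-1H-indole | Cc1ccc(cc1)S(=O)(=O)n1ccc2CC(Br)=C(Br)Cc12 | intermediate
10 | 5,6-dibromo-1-tosyl-1H-indole | Cc1ccc(cc1)S(=O)(=O)n1ccc2cc(Br)c(Br)cc21 | intermediate
11 | 5,6-dibromo-1H-indole | Brc1cc2cc[nH]c2cc1Br | intermediate
12 | 3,5,6-tribromo-1H-indole | Brc1cc2[nH]cc(Br)c2cc1Br | target

## Step count and least certain steps

Total step count: 6. Longest linear sequence: 5 steps (steps 1, 3, 4, 5, 6; the branch through step 2 is equally long).

Step 3 (key step). The most likely failure is that the cycloaddition is outrun by thermal dimerisation and radical polymerisation of 7. The diene is only a weak donor, its s-cis form is disfavoured by repulsion of the two parallel C–Br dipoles, and the aromatic dienophile 4 needs temperatures at which 7 is short-lived. The nitrous acid set free may also nitrosate or oxidise material. Raising the pressure would only change the conditions. The fallback changes the approach: the benzo ring is bought and the second benzo bromine is introduced by directed electrophilic substitution. It sets out from 2 and comes back to the route at 10. Purchased 6-bromoindoline F1 would be N-sulfonylated with 2 (pyridine, CH2Cl2) to 6-bromo-1-tosylindoline F2. Bromination (Br2, AcOH, rt) should go para to the sulfonamide nitrogen, at C5 next to the existing bromine, and give 5,6-dibromo-1-tosylindoline F3. Dehydrogenation of the five-membered ring with Mn(OAc)3 in hot acetic acid (trivalent manganese, an oxidant suited to N-sulfonyl indolines) would then give 10, from which steps 5 and 6 follow unchanged.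

Step 2. The bromide transposition may stall at the allene 6 or give mixtures, and 7 may polymerise during isolation or concentration. The fallback replaces the rearrangement by an addition–elimination sequence; it sets out from 5 and comes back at 7. Br2 (1 equiv, CH2Cl2, 0 °C) should add anti across the triple bond of 5 to give (E)-1,2,3,4-tetrabromobut-2-ene F4. NaI in acetone would then remove the two allylic bromines by iodide-induced 1,4-elimination, the reaction type used to make 1,3-dienes and ortho-quinodimethanes from 1,4-dihalo-2-enes. The resulting 7 would be washed free of iodine with aqueous Na2S2O3 and taken up in inhibited toluene.

Step 6. Over-bromination at C2 and oxidative or acid-induced decomposition of the unprotected 3-bromoindole during reaction and purification are the likely problems. The fallback changes the order of events so that bromination takes place while nitrogen is still protected; it sets out from 10 and comes back at 12. Br2 (1.05 equiv, DMF, 0 °C → rt) should brominate C3 of 10 to give 3,5,6-tribromo-1-tosyl-1H-indole F5, a robust N-sulfonyl indole that can be purified without special care. KOH in MeOH/THF at 50 °C would then remove the sulfonyl group and deliver 12 from a mild basic hydrolysis as the last operation.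

## Further compounds

F1 | step 3 | 6-bromoindoline (6-bromo-2,3-dihydro-1H-indole) | Brc1ccc2CCNc2c1
F2 | step 3 | 6-bromo-1-tosylindoline | Cc1ccc(cc1)S(=O)(=O)N1CCc2ccc(Br)cc21
F3 | step 3 | 5,6-dibromo-1-tosylindoline | Cc1ccc(cc1)S(=O)(=O)N1CCc2cc(Br)c(Br)cc21
F4 | step 2 | (E)-1,2,3,4-tetrabromobut-2-ene | BrC/C(Br)=C(Br)/CBr
F5 | step 6 | 3,5,6-tribromo-1-tosyl-1H-indole | Cc1ccc(cc1)S(=O)(=O)n1cc(Br)c2cc(Br)c(Br)cc21
A1 | alternative 1 | 5,6-bis(pinacolboryl)-1-{[2-(trimethylsilyl)ethoxy]methyl}-1H-indole | CC1(C)OB(OC1(C)C)c3cc2ccn(COCC[Si](C)(C)C)c2cc3B4OC(C)(C)C(C)(C)O4
A2 | alternative 1 | 1-{[2-(trimethylsilyl)ethoxy]methyl}pyrano[3,4-b]pyrrol-5(1H)-one | O=C1C=C2C=CN(COCC[Si](C)(C)C)C2=CO1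
A3 | alternative 1 | 1,2-bis(pinacolboryl)ethyne | CC1(C)OB(OC1(C)C)C#CB2OC(C)(C)C(C)(C)O2
A4 | alternative 1 | 5,6-dibromo-1-{[2-(trimethylsilyl)ethoxy]methyl}-1H-indole | Brc1cc2ccn(COCC[Si](C)(C)C)c2cc1Br
A5 | alternative 2 | N-(4,5-dibromo-2-formylphenyl)formamide | O=CNc1cc(Br)c(Br)cc1C=O
A6 | alternative 2 | 5,6-dibromo-1H-indole | Brc1cc2cc[nH]c2cc1Br
A7 | alternative 2 | 2-amino-4,5-dibromobenzaldehyde | Nc1cc(Br)c(Br)cc1C=O
A8 | alternative 3 | 4,5-dibromobenzyne | BrC1=CC#CC=C1Br
A9 | alternative 3 | 4,5-dibromo-2-(trimethylsilyl)phenyl trifluoromethanesulfonate | C[Si](C)(C)c1cc(Br)c(Br)cc1OS(=O)(=O)C(F)(F)F
A10 | alternative 3 | methyl 2-[(tert-butoxycarbonyl)amino]acrylate | C=C(NC(=O)OC(C)(C)C)C(=O)OC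
A11 | alternative 3 | methyl 1-(tert-butoxycarbonyl)-5,6-dibromoindoline-2-carboxylate (racemic) | COC(=O)C1Cc2cc(Br)c(Br)cc2N1C(=O)OC(C)(C)C
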